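Intermediate A cannot hold the part of the charge that is still upstream of it. Call that part the rest R: 100 minus intermediate A, intermediate B and over-reaction product, in percent of the charge. R is what remains as starting material and target, with the idle adduct's full weight.

| flask | starting material | remark | time |
|---|---|---|---|
| red | 0.20 M | run made earlier |  |
| green | 0.80 M | run made earlier |  |
| south-east | 0.40 M |  | 2.5 h |
| east | 0.40 M |  | 4.0 h |

| run | time / min | intermediate A / % | over-reaction product / % | intermediate B / % | target / % | starting material / % |
|---|---|---|---|---|---|---|
| red | 15.0 | 7.6 | 0.1 | 0.2 | 19.7 | 70.7 |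
| red | 30.0 | 14.1 | 0 | 0.4 | 31.1 | 50.9 |
| red | 50.0 | 23.1 | 0.5 | 0.3 | 39.5 | 33.3 |
| red | 60.0 | 27.9 | 0.6 | 0.3 | 41.2 | 27.3 |
| red | 80.0 | 36.2 | 0.9 | 0.8 | 41.9 | 18.0 |
| red | 90.0 | 40.4 | 1.1 | 1.1 | 40.8 | 15.1 |
| red | 120 | 50.4 | 1.7 | 2.7 | 36.5 | 8.4 |
| green | 10.0 | 4.4 | 0 | 0.3 | 14.2 | 75.8 |
| green | 15.0 | 6.7 | 0 | 0.3 | 19.9 | 66.7 |
| green | 20.0 | 8.5 | 0 | 0.3 | 24.0 | 58.9 |
| green | 30.0 | 12.9 | 0.3 | 0 | 31.4 | 47.0 |
| green | 50.0 | 20.1 | 0.3 | 0.3 | 39.4 | 30.8 |
| green | 80.0 | 32.1 | 0.6 | 1.0 | 42.4 | 18.3 |
| green | 120 | 46.2 | 1.8 | 2.1 | 38.6 | 9.5 |

(readings scatter by 0.3 percentage points)

- in percentages every species weighs as the starting material in it: one idle adduct counts as two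
- for target the idle adduct is counted in
- reactions considered so far: starting material -> intermediate A; intermediate A <-> intermediate B; starting material -> target; target -> intermediate A; target -> over-reaction product; starting material + target <-> idle adduct
- in an amount of target, one idle adduct counts as one target

* which of these there is most of at the end, counted by the starting material in it, south-east (target / intermediate A / intermediate B / starting material / over-reaction product)
* which of these there is most of at the end, counted by the starting material in it, east (target / intermediate A / intermediate B / starting material / over-reaction product)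
* amount of the one of these that there is most of at the end, in percent of the starting material charged, south-east
* amount of the one of these that there is most of at the end, in percent of the starting material charged, east

Two chemists part over the east flask. The first reckons what is made. Between 80.0 min and 120 min, intermediate A gained on average 14 percentage points in the red and green runs, reaching a mean of 48.3% at the later time. Drawn straight on, that line gives 58.9% for south-east and 90.8% for east.

The second reckons what is left. Over the same interval R fell from 62.1% to 45.2% in the red run, and from 66.3% to 49.9% in the green run. Read as a first-order decay, this gives the rest rate λ, the fraction of R lost per minute, 0.00752 min⁻¹.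

0.40 M lies midway by ratio between 0.20 M and 0.80 M, so she starts from the mean by ratio, 47.5%. Her estimate of R is then 37.9% in south-east and 19.3% in east. By that estimate the cap on intermediate A is 62.1% in south-east and 80.7% in east.

The line in east stands above its estimated cap, so by this reckoning the first chemist's view fails there. In south-east it stands under the cap, and on that shorter step it may serve. Target is part of R, so in south-east intermediate B and over-reaction product together would have to take 24 points to put intermediate A behind it. In the red run they held 4.40% at 120 min.

The forecast names intermediate A for south-east and intermediate A for east, with 57% and 68%, both under the caps. One of its grounds is that “the adduct only slightly delays things and concentration hardly matters”.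

    starting material → intermediate A (k = 7.80 × 10⁻⁵ s⁻¹)
    intermediate A ⇌ intermediate B (K = 1.30, k = 1.30 × 10⁻⁵ s⁻¹)
    starting material → target (k = 2.80 × 10⁻⁴ s⁻¹)
    target → intermediate A (k = 1.40 × 10⁻⁴ s⁻¹)
    target → over-reaction product (k = 8.30 × 10⁻⁶ s⁻¹)
    starting material + target ⇌ idle adduct, settled at all times (K = 1.00 M⁻¹)

The flasks give intermediate A at 56.8% in south-east and intermediate A at 71.2% in east, so the forecast held. The line overshoots east by 20 points and south-east by 2.2 points. R stands at 37.3% in south-east and 17.6% in east, against the reckoned 37.9% and 19.3%. For south-east read at 10 h, the same λ leaves R at 1.28%. That flask holds 0.729% target and 0% starting material, with intermediate A at 70.0% and intermediate B at 24.9%.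

All runs come from a simulation with constants of no real substance; the scatter is artificial.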